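**Retrosynthetic overview**
- Target ⇐ its tri-O-methyl ether (BBr3) ⇐ saturated 20-membered macrocyclic C3 ketone (Wolff–Kishner removal of C=O).
- Macrocyclic ketone ⇐ ring-closing metathesis (C6=C7) and hydrogenation of an open-chain diaryl ether dienyl ketone.
- Dienyl ketone ⇐ conjugate reduction of an enone made by the key intermolecular Claisen–Schmidt aldol condensation (C1–C2 bond) of a diaryl ether benzaldehyde with hex-5-en-2-one.
- Diaryl ether aldehyde ⇐ Ullmann coupling of 3-methoxy-5-(non-8-enyl)phenol (ring A) with 2-bromo-3,5-dimethoxybenzaldehyde (ring B).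
- Ring order: both benzene rings are bought, the diaryl ether links them first, and the 20-membered macrocycle is the only ring formed, last, by metathesis.

Assumption: the SMILES has no stereodescriptor and the 20-membered ansa ring is too loose for stable planar chirality, so the target is treated as one achiral compound and no stereocentre has to be set.

Chain numbering used below: C1 is the chain carbon on ring B (the ring with two oxygens besides the ether oxygen), C14 the chain carbon on ring A.

**Step 1**
Reactants: 1 3,5-dimethoxybenzyl bromide; 2 8-bromooct-1-ene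
Product: 4 1,3-dimethoxy-5-(non-8-en-1-yl)benzene, via oct-7-en-1-ylmagnesium bromide 3 (not isolated)
Conditions: 2, Mg, cat. I2, THF, reflux; then add to 1, Li2CuCl4 (3 mol %), THF, −78 °C → rt
Reagents that add atoms: none
Why: Kochi-type copper-catalysed sp3–sp3 cross-coupling of a primary alkyl Grignard reagent with a benzylic bromide is fast at low temperature and leaves the remote terminal alkene untouched.

**Step 2**
Reactants: 4 1,3-dimethoxy-5-(non-8-en-1-yl)benzene
Product: 5 3-methoxy-5-(non-8-en-1-yl)phenol
Conditions: NaSEt (3 equiv), DMF, 140 °C; then 1 M HCl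
Reagents that add atoms: none
Why: Thiolate SN2 O-demethylation of an aryl methyl ether stops after one methyl group because the phenoxide formed deactivates the second methoxy group towards further attack.

**Step 3**
Reactants: 6 3,5-dimethoxybenzaldehyde
Product: 7 2-bromo-3,5-dimethoxybenzaldehyde
Conditions: NBS (1.05 equiv), MeCN, 0 °C → rt
Reagents that add atoms: N-bromosuccinimide, O=C1CCC(=O)N1Br
Why: Electrophilic aromatic bromination goes to C2 (ortho to one methoxy group and para to the other) and not to the crowded C4 between the two methoxy groups.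

**Step 4**
Reactants: 5 3-methoxy-5-(non-8-en-1-yl)phenol; 7 2-bromo-3,5-dimethoxybenzaldehyde
Product: 8 3,5-dimethoxy-2-[3-methoxy-5-(non-8-en-1-yl)phenoxy]benzaldehyde
Conditions: CuI (10 mol %), picolinic acid (20 mol %), K3PO4 (2 equiv), DMSO, 90 °C
Reagents that add atoms: none
Why: Ullmann-type copper-catalysed diaryl ether coupling with a ligand suited to hindered partners is helped by the ortho-formyl group, which activates the C–Br bond, and the terminal alkene is inert.

**Step 5**
Reactants: 8 3,5-dimethoxy-2-[3-methoxy-5-(non-8-en-1-yl)phenoxy]benzaldehyde; 9 hex-5-en-2-one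
Product: 11 (1E)-1-{3,5-dimethoxy-2-[3-methoxy-5-(non-8-en-1-yl)phenoxy]phenyl}hepta-1,6-dien-3-one, via racemic β-hydroxy ketone aldol adduct 10 (not isolated)
Conditions: 9 (5 equiv), 10% aq NaOH, EtOH–THF, 0 °C → rt
Reagents that add atoms: none
Why: In this Claisen–Schmidt crossed aldol condensation the aryl aldehyde cannot enolise, the methyl ketone reacts at its methyl group under thermodynamic control, and E1cB dehydration of the racemic aldol gives the conjugated E-enone, which erases the transient carbinol stereocentre.

**Step 6**
Reactants: 11 (1E)-1-{3,5-dimethoxy-2-[3-methoxy-5-(non-8-en-1-yl)phenoxy]phenyl}hepta-1,6-dien-3-one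
Product: 12 1-{3,5-dimethoxy-2-[3-methoxy-5-(non-8-en-1-yl)phenoxy]phenyl}hept-6-en-3-one
Conditions: [(Ph3P)CuH]6 (0.4 equiv), H2O (5 equiv), degassed toluene, rt
Reagents that add atoms: none
Why: Copper hydride conjugate reduction (Stryker reduction) delivers hydride only to the polarised enone C=C and leaves both terminal alkenes and the ketone intact, which removes the styryl enone that would otherwise close to cyclopentenone in the metathesis step.

**Step 7**
Reactants: 12 1-{3,5-dimethoxy-2-[3-methoxy-5-(non-8-en-1-yl)phenoxy]phenyl}hept-6-en-3-one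
Product: 13 20-membered macrocyclic keto-alkene (tri-O-methyl; C3 ketone; C6=C7 alkene as E/Z mixture)
Conditions: second-generation Grubbs catalyst RuCl2(=CHPh)(PCy3)(H2IMes) (10 mol %), 1,4-benzoquinone (20 mol %), CH2Cl2 (1 mM), 40 °C
Reagents that add atoms: none
Why: Ring-closing olefin metathesis of two unhindered terminal alkenes at high dilution closes the strain-free 20-membered ring with loss of ethene, and the E/Z ratio does not matter because the alkene is hydrogenated next.

**Step 8**
Reactants: 13 20-membered macrocyclic keto-alkene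
Product: 14 saturated 20-membered macrocyclic C3 ketone (tri-O-methyl)
Conditions: H2 (1 atm), 10% Pd/C, EtOAc, rt
Reagents that add atoms: none
Why: Heterogeneous catalytic hydrogenation saturates the disubstituted ring alkene while the dialkyl ketone, the aryl methyl ethers and the diaryl ether are inert at 1 atm H2.

**Step 9**
Reactants: 14 saturated 20-membered macrocyclic C3 ketone
Product: 16 tri-O-methyl ether of the target, via macrocyclic ketone hydrazone 15 (not isolated)
Conditions: N2H4·H2O, KOH, diethylene glycol, 130 °C then 195 °C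
Reagents that add atoms: none
Why: Wolff–Kishner reduction (Huang-Minlon modification) turns the unhindered dialkyl ketone into CH2 through its hydrazone with loss of N2, and the base-stable aryl ethers survive as they do in classical alkylresorcinol dimethyl ether syntheses.

**Step 10**
Reactants: 16 tri-O-methyl ether of the target
Product: 17 target macrocycle CNP0173380.0
Conditions: BBr3 (6 equiv), CH2Cl2, −78 °C → rt; then H2O
Reagents that add atoms: none
Why: Lewis-acid aryl methyl ether cleavage with BBr3 removes all three methyl groups by bromide SN2 attack on the O-complexed methyl carbon, whereas the diaryl ether is not cleaved, which gives the achiral target.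

**Compound list**
1 | 3,5-dimethoxybenzyl bromide | COc1cc(CBr)cc(OC)c1 | starting material
2 | 8-bromooct-1-ene | C=CCCCCCCBr | starting material
3 | oct-7-en-1-ylmagnesium bromide | C=CCCCCCC[Mg]Br | intermediate
4 | 1,3-dimethoxy-5-(non-8-en-1-yl)benzene | COc1cc(CCCCCCCC=C)cc(OC)c1 | intermediate
5 | 3-methoxy-5-(non-8-en-1-yl)phenol | COc1cc(O)cc(CCCCCCCC=C)c1 | intermediate
6 | 3,5-dimethoxybenzaldehyde | COc1cc(C=O)cc(OC)c1 | starting material
7 | 2-bromo-3,5-dimethoxybenzaldehyde | COc1cc(C=O)c(Br)c(OC)c1 | intermediate
8 | 3,5-dimethoxy-2-[3-methoxy-5-(non-8-en-1-yl)phenoxy]benzaldehyde | COc1cc(C=O)c(Oc2cc(OC)cc(CCCCCCCC=C)c2)c(OC)c1 | intermediate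
9 | hex-5-en-2-one | CC(=O)CCC=C | starting material
10 | racemic 1-{3,5-dimethoxy-2-[3-methoxy-5-(non-8-en-1-yl)phenoxy]phenyl}-1-hydroxyhept-6-en-3-one | COc1cc(C(O)CC(=O)CCC=C)c(Oc2cc(OC)cc(CCCCCCCC=C)c2)c(OC)c1 | intermediate
11 | (1E)-1-{3,5-dimethoxy-2-[3-methoxy-5-(non-8-en-1-yl)phenoxy]phenyl}hepta-1,6-dien-3-one | COc1cc(/C=C/C(=O)CCC=C)c(Oc2cc(OC)cc(CCCCCCCC=C)c2)c(OC)c1 | intermediate
12 | 1-{3,5-dimethoxy-2-[3-methoxy-5-(non-8-en-1-yl)phenoxy]phenyl}hept-6-en-3-one | COc1cc(CCC(=O)CCC=C)c(Oc2cc(OC)cc(CCCCCCCC=C)c2)c(OC)c1 | intermediate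
13 | 20-membered macrocyclic keto-alkene, tri-O-methyl, C3 ketone, C6=C7 alkene (E/Z mixture, drawn without alkene descriptor) | COc1cc2cc(c1)Oc1c(OC)cc(OC)cc1CCC(=O)CCC=CCCCCCCC2 | intermediate
14 | saturated 20-membered macrocyclic C3 ketone, tri-O-methyl | COc1cc2cc(c1)Oc1c(OC)cc(OC)cc1CCC(=O)CCCCCCCCCCC2 | intermediate
15 | hydrazone of macrocyclic ketone 14 | COc1cc2cc(c1)Oc1c(OC)cc(OC)cc1CCC(=NN)CCCCCCCCCCC2 | intermediate
16 | tri-O-methyl ether of the target | COc1cc2cc(c1)Oc1c(OC)cc(OC)cc1CCCCCCCCCCCCCC2 | intermediate
17 | target CNP0173380.0 (achiral) | Oc1cc2cc(c1)Oc1c(O)cc(O)cc1CCCCCCCCCCCCCC2 | target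

**Totals**
Total step count: 10.
Longest linear sequence: 9 steps (steps 1, 2, 4, 5, 6, 7, 8, 9, 10 from 1 and 2).

**Three steps most likely to fail, with fallbacks**

Step 4 (Ullmann coupling at a bromide flanked by CHO and OMe; risk of slow coupling or hydrodebromination). The fallback sets out from 6, with 5 as partner, and comes back to the route at 8. Aldehyde 6 is fluorinated with Selectfluor in MeCN at the same C2 position that bromination uses, giving 2-fluoro-3,5-dimethoxybenzaldehyde F1. F1 then undergoes copper-free nucleophilic aromatic substitution with phenol 5 (Cs2CO3, DMAc, 130 °C), activated by the ortho-formyl group, to give 8.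

Step 5 (Claisen–Schmidt condensation; risk of condensation at the ketone CH2 side, double condensation or Michael follow-up). The fallback sets out from 9, with 8 as partner, and comes back at 11 through 10, which is now isolated. Ketone 9 is converted with LiN(iPr)2 (THF, −78 °C) and Me3SiCl into its kinetic silyl enol ether trimethyl(hexa-1,5-dien-2-yloxy)silane F2, which fixes the methyl-side regiochemistry. A BF3·OEt2-promoted Mukaiyama aldol addition of F2 to 8 (CH2Cl2, −78 °C) gives β-hydroxy ketone 10 after aqueous work-up. Acid-catalysed dehydration of this benzylic aldol (cat. p-TsOH, toluene, 50 °C) then gives E-enone 11.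

Step 7 (macrocyclic metathesis; risk of oligomers, and of catalyst sequestration by six-membered chelation of the C3 ketone to the ruthenium carbene formed at C6). The fallback sets out from 12 and comes back at 13. The ketone of 12 is masked with ethylene glycol (cat. p-TsOH, toluene, Dean–Stark) to give the diene ethylene ketal F3. The non-chelating ketal carbon also biases the chain towards folding. Ring-closing metathesis of F3 under the step 7 conditions gives the macrocyclic alkene ethylene ketal F4, and aqueous HCl in THF at rt releases keto-alkene 13.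

**Further compounds**
F1 | step 4 | 2-fluoro-3,5-dimethoxybenzaldehyde | COc1cc(C=O)c(F)c(OC)c1
F2 | step 5 | trimethyl(hexa-1,5-dien-2-yloxy)silane | C=C(CCC=C)O[Si](C)(C)C
F3 | step 7 | diene ethylene ketal: 2-(but-3-en-1-yl)-2-(2-{3,5-dimethoxy-2-[3-methoxy-5-(non-8-en-1-yl)phenoxy]phenyl}ethyl)-1,3-dioxolane | COc1cc(CCC2(CCC=C)OCCO2)c(Oc3cc(OC)cc(CCCCCCCC=C)c3)c(OC)c1
F4 | step 7 | macrocyclic alkene ethylene ketal (C3 dioxolane of 13, E/Z mixture) | COc1cc2cc(c1)Oc1c(OC)cc(OC)cc1CCC1(CCC=CCCCCCCC2)OCCO1
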